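**Retrosynthetic overview** (labdane numbering C1–C20 is used for every intermediate)

1. Side chain last: C12–C13 by B-alkyl Suzuki–Miyaura coupling of a C9-vinyl diene with 4-bromofuran-2(5H)-one; C9–C11 by Stille coupling of the C9 enol triflate; the 6β-acetate from the C6 ketone by hydride delivery to the α face.
2. Ring A is the last carbocycle formed: C1–C2 and C4–C5 are made in one flask by inserting the C2–C3–C4(Me)2 unit of 4-bromo-2-methylbut-1-ene into the C1–C5 bond of a cyclopropane fused to ring B.
3. Enabling feature: C6 is a carbonyl carbon bonded to C5, and C1 is a CH2 on the quaternary C10. A cyclopropane C1–C5–C10 fused to the cyclohexenone ring B is therefore a ketone-activated σ bond whose cleavage gives a β-hydrogen-free alkylmetal at C1 and a regiodefined dienol ether at C5.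
4. Ring B comes from 3,5-dimethylphenol (its OH carbon is C6, its methyl carbons are C8 and C10) by dearomatization to the quinone monoketal; the C9 ketal of (R,R)-hydrobenzoin directs the cyclopropanation that sets C10.
5. Order of ring formation: ring B (from the arene), the temporary cyclopropane, ring A (key step); the butenolide is attached as an intact ring.

Key step: step 4

Assumption: in step 3 the ylide is taken to add anti to the nearer phenyl group of the (R,R)-ketal; if the sense of induction were the opposite, the same route would be run with the equally available (S,S)-diol.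

**Step 1**
Reactants: 1 3,5-dimethylphenol
Product: 3 4,4-dimethoxy-3,5-dimethylcyclohexa-2,5-dien-1-one, via 4-methoxy-3,5-dimethylphenol 2 (not isolated)
Conditions: PhI(OAc)2 (2.2 equiv), MeOH, 0 °C to rt
Reagents that add atoms: methanol, CO
Why: Hypervalent-iodine oxidative dearomatization of a para-unsubstituted phenol in methanol should first install the 4-methoxy group (2) and then convert 2 into the quinone monoketal 3, which already holds C6 with its oxygen, the C8 and C10 methyl groups and a masked C9 carbonyl; no stereocenter is formed.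

**Step 2**
Reactants: 3 4,4-dimethoxy-3,5-dimethylcyclohexa-2,5-dien-1-one, 4 (1R,2R)-1,2-diphenylethane-1,2-diol
Product: 5 (2R,3R)-6,10-dimethyl-2,3-diphenyl-1,4-dioxaspiro[4.5]deca-6,9-dien-8-one
Conditions: BF3·OEt2 (10 mol%), DME, 0 °C to rt
Reagents that add atoms: none
Why: Acid-catalysed transketalization of a quinone monoketal with a 1,2-diol should give the C2-symmetric ketal, in which the two enone halves are homotopic and their faces diastereotopic; no new stereocenter is formed.

**Step 3**
Reactants: 5 (2R,3R)-6,10-dimethyl-2,3-diphenyl-1,4-dioxaspiro[4.5]deca-6,9-dien-8-one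
Product: 6 (1R,6S,4'R,5'R)-4,6-dimethyl-4',5'-diphenylspiro[bicyclo[4.1.0]hept-3-ene-5,2'-[1,3]dioxolan]-2-one (cyclopropane C1–C5–C10 cis-fused to ring B; 5R,10S)
Conditions: Me3S(O)I (1.05 equiv), NaH, DMSO, rt to 50 °C
Reagents that add atoms: trimethylsulfoxonium iodide, C[S+](C)(C)=O.[I-]
Why: In this Corey–Chaykovsky cyclopropanation the sulfoxonium ylide should add to the β-carbon C10 of either (equivalent) enone and the enolate should close at C5; approach anti to the nearer phenyl group of the ketal sets C10 (S), and C5 follows because the three-membered ring can only be cis-fused.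

**Step 4**
Reactants: 6 cyclopropane-fused enone ketal, 7 4-bromo-2-methylbut-1-ene
Product: 10 trans-fused bicyclic enone ketal (5S,10S; ring A with 4,4-dimethyl; C6 ketone conjugated to C7=C8 bearing the 8-methyl; C9 as the (R,R)-hydrobenzoin ketal; 10-methyl), via (3-methylbut-3-en-1-yl)zinc bromide 8 (not isolated), via silyl dienol ether 9 (not isolated)
Conditions: 7, Zn, LiCl, THF, 40 °C; then 6, NiBr2·DME (10 mol%), terpyridine (10 mol%), Me3SiCl, THF, rt; then CH2Cl2 in place of THF, TfOH (1.5 equiv), −78 to −20 °C
Reagents that add atoms: none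
Why: Proposed new method: low-valent nickel–terpyridine, with Me3SiCl bound at the C6 carbonyl, should insert into the C1–C5 bond of the fused cyclopropane (the bond to the CH2 carbon, which is the less hindered one and the one aligned with the carbonyl π system), the β-hydrogen-free alkylnickel at C1 should be alkylated by zinc reagent 8 (bond C1–C2) while C5 is released as the silyl dienol ether 9, and TfOH should then protonate the 1,1-disubstituted alkene to the tertiary C4 cation, which C5 of the dienol ether captures (bond C4–C5) before loss of the silyl group returns the C6 enone. The closest known reaction types are the nickel-catalysed ring-opening cross-coupling of cyclopropyl ketones with organozinc halides and chlorosilanes to γ-substituted silyl enol ethers, and the proton-initiated cation–olefin cyclization that ends on a silyl enol ether; new is their union in one flask on a cyclopropane-fused cyclohexenone, which amounts to inserting a three-carbon unit into a cyclopropane bond. Ring A closes as a 6-(enolexo) alkylation through a chair-like transition state in which the nucleophilic C5 attacks the cationic C4. C10 is not touched and keeps the configuration set in step 3, whereas the new centre C5 lies α to the C6 carbonyl and should equilibrate through the dienol under the acidic conditions to the trans-fused (5S) isomer, in which the C4–C5 bond is equatorial on ring B. The step needs cleavage of C1–C5 and not of C5–C10, and homoconjugate and not conjugate delivery of the alkyl group; the first is secured by the quaternary C10, the second by the fully substituted, ketal-flanked β-carbon C8.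

**Step 5**
Reactants: 10 trans-fused bicyclic enone ketal
Product: 11 (5S,6R,10S)-6β-allylic alcohol (C6–OH, C7=C8, C9 ketal)
Conditions: NaBH4, CeCl3·7H2O, MeOH, −40 °C
Reagents that add atoms: none
Why: Luche reduction should reduce only the carbonyl of the enone (1,2-reduction); hydride should attack C6 from the α face, away from the axial methyl groups on C4 and C10 that cover the β face, which sets the 6β (6R) alcohol.

**Step 6**
Reactants: 11 6β-allylic alcohol
Product: 12 (5S,6R,10S)-6β-acetate (C7=C8, C9 ketal)
Conditions: Ac2O, DMAP, Et3N, CH2Cl2, 40 °C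
Reagents that add atoms: acetic anhydride, CC(=O)OC(C)=O
Why: DMAP-catalysed acylation should acetylate the hindered axial secondary alcohol; no stereocenter is touched.

**Step 7**
Reactants: 12 6β-acetate ketal
Product: 13 (5S,6R,10S)-6β-acetoxy enone (C9 ketone conjugated to C8=C7)
Conditions: TsOH·H2O (cat.), acetone/H2O, 40 °C
Reagents that add atoms: water, O
Why: Acid-catalysed hydrolysis of the allylic ketal, which ionizes to an allyl-stabilised oxocarbenium ion, should release the C9 ketone as the conjugated enone and return diol 4, while the acetate and the ring-fusion centres stay as they are.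

**Step 8**
Reactants: 13 6β-acetoxy enone
Product: 15 (5S,6R,10S)-C9 enol triflate (C8=C9, C7 as CH2, 6β-OAc), via lithium enolate 14 (not isolated)
Conditions: LiBH(s-Bu)3, THF, −78 °C; then PhNTf2, −78 to 0 °C
Reagents that add atoms: N-phenyl-bis(trifluoromethanesulfonimide), O=S(=O)(N(c1ccccc1)S(=O)(=O)C(F)(F)F)C(F)(F)F
Why: Conjugate (1,4-) reduction of the α-methyl enone by the hindered borohydride (hydride to C7) should give enolate 14 with the double bond fixed at C8=C9, and O-triflation traps this regiochemistry; no stereocenter is formed.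

**Step 9**
Reactants: 15 C9 enol triflate
Product: 16 (5S,6R,10S)-9-vinyl diene (C8=C9–C11=C12, 6β-OAc)
Conditions: CH2=CHSnBu3, Pd(PPh3)4 (5 mol%), LiCl, THF, 65 °C
Reagents that add atoms: tributyl(vinyl)stannane, C=C[Sn](CCCC)(CCCC)CCCC
Why: Stille cross-coupling of the enol triflate with the vinylstannane should replace the triflate by the vinyl group that supplies C11 and C12, with the tetrasubstituted C8=C9 alkene retained.

**Step 10**
Reactants: 16 9-vinyl diene, 17 4-bromofuran-2(5H)-one
Product: 19 6β-acetoxylabda-8,13-dien-15,16-olide (CNP0128495.1), via B-alkyl-9-borabicyclononane 18 (not isolated)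
Conditions: 9-BBN, THF, 0 °C to rt; then 17, PdCl2(dppf) (5 mol%), AsPh3, K3PO4, DMF/H2O, rt
Reagents that add atoms: none
Why: Hydroboration with the bulky 9-BBN should occur only at the terminal vinyl CH2 (anti-Markovnikov), and B-alkyl Suzuki–Miyaura coupling of borane 18 with the β-bromobutenolide should form C12–C13 without touching the acetate, the tetrasubstituted alkene or the lactone.

**Compound list**

1 | 3,5-dimethylphenol | Cc1cc(C)cc(O)c1 | starting material
2 | 4-methoxy-3,5-dimethylphenol | COc1c(C)cc(O)cc1C | intermediate
3 | 4,4-dimethoxy-3,5-dimethylcyclohexa-2,5-dien-1-one | COC1(OC)C(C)=CC(=O)C=C1C | intermediate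
4 | (1R,2R)-1,2-diphenylethane-1,2-diol ((R,R)-hydrobenzoin) | O[C@H](c1ccccc1)[C@H](O)c1ccccc1 | starting material
5 | (2R,3R)-6,10-dimethyl-2,3-diphenyl-1,4-dioxaspiro[4.5]deca-6,9-dien-8-one | O=C1C=C(C)C2(O[C@H](c3ccccc3)[C@@H](c3ccccc3)O2)C(C)=C1 | intermediate
6 | (1R,6S,4'R,5'R)-4,6-dimethyl-4',5'-diphenylspiro[bicyclo[4.1.0]hept-3-ene-5,2'-[1,3]dioxolan]-2-one (5R,10S in labdane numbering) | O=C1C=C(C)C2(O[C@H](c3ccccc3)[C@@H](c3ccccc3)O2)[C@@]3(C)C[C@@H]13 | intermediate
7 | 4-bromo-2-methylbut-1-ene | C=C(C)CCBr | starting material
8 | (3-methylbut-3-en-1-yl)zinc bromide | C=C(C)CC[Zn]Br | intermediate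
9 | (2R,3R,6S)-6,10-dimethyl-6-(4-methylpent-4-en-1-yl)-2,3-diphenyl-8-(trimethylsilyloxy)-1,4-dioxaspiro[4.5]deca-7,9-diene | C[Si](C)(C)OC1=C[C@](C)(CCCC(C)=C)C2(O[C@H](c3ccccc3)[C@@H](c3ccccc3)O2)C(C)=C1 | intermediate
10 | trans-fused bicyclic enone ketal (5S,10S): 4,4,8,10-tetramethyl, C6 ketone, C7=C8, C9 as (R,R)-hydrobenzoin ketal | O=C1C=C(C)C3(O[C@H](c4ccccc4)[C@@H](c4ccccc4)O3)[C@@]2(C)CCCC(C)(C)[C@H]12 | intermediate
11 | (5S,6R,10S)-6β-hydroxy analogue of 10 | O[C@@H]1C=C(C)C3(O[C@H](c4ccccc4)[C@@H](c4ccccc4)O3)[C@@]2(C)CCCC(C)(C)[C@H]12 | intermediate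
12 | (5S,6R,10S)-6β-acetoxy analogue of 10 | CC(=O)O[C@@H]1C=C(C)C3(O[C@H](c4ccccc4)[C@@H](c4ccccc4)O3)[C@@]2(C)CCCC(C)(C)[C@H]12 | intermediate
13 | (5S,6R,10S)-6β-acetoxy-4,4,8,10-tetramethyl bicyclic enone (C9 ketone, C7=C8) | CC(=O)O[C@@H]1C=C(C)C(=O)[C@@]2(C)CCCC(C)(C)[C@H]12 | intermediate
14 | lithium C9 enolate of the 7,8-dihydro form of 13 (C8=C9) | CC(=O)O[C@@H]1CC(C)=C(O[Li])[C@@]2(C)CCCC(C)(C)[C@H]12 | intermediate
15 | (5S,6R,10S)-6β-acetoxy C9 enol triflate (C8=C9) | CC(=O)O[C@@H]1CC(C)=C(OS(=O)(=O)C(F)(F)F)[C@@]2(C)CCCC(C)(C)[C@H]12 | intermediate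
16 | (5S,6R,10S)-6β-acetoxy-9-vinyl diene | CC(=O)O[C@@H]1CC(C)=C(C=C)[C@@]2(C)CCCC(C)(C)[C@H]12 | intermediate
17 | 4-bromofuran-2(5H)-one | O=C1C=C(Br)CO1 | starting material
18 | B-(C12-alkyl)-9-borabicyclo[3.3.1]nonane from 16 | CC(=O)O[C@@H]1CC(C)=C(CCB3C4CCCC3CCC4)[C@@]2(C)CCCC(C)(C)[C@H]12 | intermediate
19 | (5S,6R,10S)-6β-acetoxylabda-8,13-dien-15,16-olide (CNP0128495.1) | CC(=O)O[C@@H]1CC(C)=C(CCC2=CC(=O)OC2)[C@@]2(C)CCCC(C)(C)[C@H]12 | target

**Step count and risks**

Total step count: 10 (one linear sequence; 4, 7 and 17 are purchased). Longest linear sequence: 10 steps, from 1 to 19.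

Steps most likely to fail:

Step 4 (Proposed new method). Nickel may insert into the C5–C10 bond or the organozinc may add in conjugate fashion to the enone; in the acid stage, proton loss from the tertiary cation or ionization of the ketal may outrun ring closure. The fallback makes the two bonds one at a time by classical reactions. It sets out from 6: homoconjugate addition of the cuprate made from (3-methylbut-3-en-1-yl)magnesium bromide (CuBr·SMe2, Me3SiCl, THF, −40 °C) and aqueous work-up should give the ring-opened enone F1, which is isolated. A thermal Conia-ene reaction of F1 (sealed tube, about 300 °C) should then proceed through its cross-conjugated dienol, the only enol available because C7 is sp2, to form C4–C5 and turn the terminal CH2 into the second C4 methyl group. Equilibration at C5 brings the material back to the route at 10.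

Step 3. Ylide addition at the hindered, fully substituted β-carbon may be slow, and facial discrimination by the ketal phenyl groups may be poor. The fallback delivers the methylene from a hydroxyl group and sets out from 5: Luche reduction should give the dienol F2 (C6 is not stereogenic because the two ring halves are homotopic). Hydroxyl-directed Simmons–Smith cyclopropanation (Et2Zn, CH2I2, CH2Cl2, 0 °C) should then occur on the alkene whose hydroxyl-bearing face is not covered by a phenyl group and give the cyclopropyl carbinol F3. Oxidation of this allylic alcohol (MnO2, CH2Cl2) returns to the route at 6.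

Step 7. Under the hydrolysis conditions the allylic acetate may ionize or acetic acid may be eliminated from the γ-acetoxy enone. The fallback removes the ketal before C6 is reduced and sets out from 10: hydrolysis (TsOH·H2O, acetone/H2O) should give the ene-dione F4. Luche reduction should then take place at the C6 carbonyl, which is less hindered than the C9 carbonyl flanked by the quaternary C10, again from the α face, and give the hydroxy enone F5. Acetylation (Ac2O, DMAP) returns to the route at 13.

**Further compounds**

F1 | step 4 | (2R,3R,6S)-6,10-dimethyl-6-(4-methylpent-4-en-1-yl)-2,3-diphenyl-1,4-dioxaspiro[4.5]dec-9-en-8-one | O=C1C[C@](C)(CCCC(C)=C)C2(O[C@H](c3ccccc3)[C@@H](c3ccccc3)O2)C(C)=C1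
F2 | step 3 | (2R,3R)-6,10-dimethyl-2,3-diphenyl-1,4-dioxaspiro[4.5]deca-6,9-dien-8-ol | OC1C=C(C)C2(O[C@H](c3ccccc3)[C@@H](c3ccccc3)O2)C(C)=C1
F3 | step 3 | cyclopropyl carbinol corresponding to 6, hydroxyl syn to the cyclopropane CH2 | O[C@H]1C=C(C)C2(O[C@H](c3ccccc3)[C@@H](c3ccccc3)O2)[C@@]3(C)C[C@@H]13
F4 | step 7 | (5S,10S)-4,4,8,10-tetramethyl bicyclic ene-dione (C6 and C9 ketones, C7=C8) | O=C1C=C(C)C(=O)[C@@]2(C)CCCC(C)(C)[C@H]12
F5 | step 7 | (5S,6R,10S)-6β-hydroxy enone (C9 ketone, C7=C8) | O[C@@H]1C=C(C)C(=O)[C@@]2(C)CCCC(C)(C)[C@H]12
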